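**Retrosynthetic overview**
1. Target ⇒ its aryl silyl ether ⇒ three successive Mitsunobu esterifications (inversion at C-6 of the alcohol) of one cyclobutane triacid whose carboxyls are unmasked one at a time (free acid, then methyl enoate, then tert-butyl ester), each with one molecule of 6-epi-incarvilline.
2. 6-epi-Incarvilline ⇒ bicyclic keto-lactam: the piperidinone ring is closed onto a cyclopentenone by an intramolecular Michael addition of a phosphonoacetamide (sets the cis ring fusion); the 4-methyl group comes from HWE methylenation and convex-face hydrogenation.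
3. The cyclopentenone ⇒ ring-closing metathesis of a diene whose C-7a stereocentre comes from an organocatalytic propanal/nitrodiene Michael addition.
4. Cyclobutane core ⇒ methyl coumalate (photochemical 4π closure, hydrogenation); substituents by two amide-directed C–H couplings (enantioselective vinylation, then arylation after epimerisation); side chain by B-alkyl Suzuki coupling.
5. Ring order: cyclopentene, then piperidinone (alcohol branch); cyclobutane independently (core branch); no ring is formed after the fragments are joined.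

Assumption: in step 21 the antipode of the chiral oxazoline ligand that delivers the drawn (1R,2S,3S) product is used; the target is taken exactly as the given SMILES.

**Alcohol branch**

Step 1
Reactants: 1 (E)-cinnamaldehyde; 2 nitromethane
Product: 4 (1E,3E)-1-nitro-4-phenylbuta-1,3-diene, via nitro alcohol 3 (not isolated)
Conditions: NaOH, MeOH/H2O, 0–10 °C; then cold 4 M HCl
Reagents that add atoms: none
Why: Henry (nitroaldol) addition followed by acid-promoted dehydration gives the conjugated E,E-nitrodiene, the thermodynamic geometry.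

Step 2
Reactants: 5 propanal; 4 nitrodiene
Product: 7 nitro acetal, via Michael aldehyde 6 (not isolated)
Conditions: 5 (3 equiv), (S)-α,α-diphenylprolinol trimethylsilyl ether (10 mol %), toluene, 0 °C; then HC(OMe)3, TsOH·H2O (cat.), MeOH, rt
Reagents that add atoms: trimethyl orthoformate, COC(OC)OC
Why: Enamine-catalysed asymmetric Michael addition (1,4 to the nitro group), in which the shielded enamine face sets C3 as R (the later C-7a) with syn C2, followed by acetalisation of the labile aldehyde.

Step 3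
Reactants: 7 nitro acetal
Product: 9 Boc carbamate, via primary amine 8 (not isolated)
Conditions: LiAlH4, THF, 0 °C → rt; water quench, filter; then Boc2O, CH2Cl2, rt
Reagents that add atoms: di-tert-butyl dicarbonate, CC(C)(C)OC(=O)OC(=O)OC(C)(C)C
Why: Hydride reduction of the primary nitroalkane to the amine (acetal and isolated alkene are inert) and carbamate formation, with no stereocentre touched.

Step 4
Reactants: 9 Boc carbamate
Product: 10 N-methyl carbamate
Conditions: NaH, MeI, DMF, 0 °C → rt
Reagents that add atoms: iodomethane, CI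
Why: SN2 N-alkylation of the carbamate anion.

Step 5
Reactants: 10 N-methyl carbamate
Product: 11 aldehyde
Conditions: PPTS (0.3 equiv), acetone/H2O 4:1, 55 °C
Reagents that add atoms: water, O
Why: Mild acid-catalysed acetal hydrolysis leaves the Boc group intact; partial epimerisation α to the aldehyde is harmless because that centre is equilibrated in step 12.

Step 6
Reactants: 11 aldehyde
Product: 12 allylic alcohol
Conditions: vinylmagnesium bromide, THF, −78 °C; aqueous work-up
Reagents that add atoms: vinylmagnesium bromide, C=C[Mg]Br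
Why: Grignard 1,2-addition; the new carbinol centre is unselective and is removed by the oxidation in step 8.

Step 7
Reactants: 12 allylic alcohol
Product: 13 cyclopentenol
Conditions: second-generation Grubbs catalyst (5 mol %), CH2Cl2 (0.01 M), 40 °C
Reagents that add atoms: none
Why: Ring-closing metathesis between the vinyl carbinol and the styryl alkene forms the five-membered ring and expels styrene.

Step 8
Reactants: 13 cyclopentenol
Product: 14 Boc enone
Conditions: Dess–Martin periodinane, CH2Cl2, 0 °C → rt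
Reagents that add atoms: none
Why: Dess–Martin oxidation converts both carbinol epimers into the cyclopentenone under neutral conditions that leave the γ-stereocentre (later C-7a) untouched.

Step 9
Reactants: 14 Boc enone
Product: 16 phosphonoacetamide enone, via ammonium salt 15 (not isolated)
Conditions: TFA/CH2Cl2, 0 °C, evaporate; then (EtO)2P(O)CH2CO2H, EDC·HCl, HOBt, i-Pr2NEt, CH2Cl2, 0 °C → rt
Reagents that add atoms: (diethoxyphosphoryl)acetic acid, CCOP(=O)(CC(=O)O)OCC
Why: Boc acidolysis followed at once by carbodiimide amide coupling, so the free secondary amine is acylated before it can add to the enone.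

Step 10
Reactants: 16 phosphonoacetamide enone
Product: 17 phosphono keto-lactam
Conditions: LiCl (2 equiv), DBU (1 equiv), MeCN, 0 °C → rt
Reagents that add atoms: none
Why: Intramolecular Michael addition (6-exo-trig) of the lithium-chelated phosphonoacetamide carbanion to the enone β-carbon; the tether delivers it to the face of its own CH2N arm, so H-4a is cis to H-7a (cis ring fusion).

Step 11
Reactants: 17 phosphono keto-lactam
Product: 18 α-methylene keto-lactam
Conditions: NaH (1.1 equiv), THF, 0 °C; then paraformaldehyde, rt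
Reagents that add atoms: formaldehyde (as paraformaldehyde), C=O
Why: Horner–Wadsworth–Emmons olefination with formaldehyde turns the phosphonate carbon into an exocyclic methylene and erases the C-4 mixture.

Step 12
Reactants: 18 α-methylene keto-lactam
Product: 20 keto-lactam, via 7-epimer 19 (not isolated)
Conditions: H2 (1 atm), Pd/C, EtOAc, rt; filter; then K2CO3 (0.2 equiv), MeOH, rt
Reagents that add atoms: none
Why: Heterogeneous hydrogenation from the convex face (the face of H-4a and H-7a) sets C-4 as R, and base equilibration of the ketone α-carbon then gives the thermodynamic 7-methyl trans to C-1 (7S).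

Step 13
Reactants: 20 keto-lactam
Product: 21 6-epi-incarvilline
Conditions: LiAlH4, THF, 0 °C → reflux; water quench
Reagents that add atoms: none
Why: LiAlH4 reduces the lactam to the amine and the ketone to the alcohol; hydride attacks the convex face, syn to the 7-methyl as small hydrides do with 2-methylcyclopentanones, giving the 6S alcohol (OH on the concave face).

**Side reagents**

Step 14
Reactants: 22 methyl acetoacetate
Product: 23 methyl (E)-enol triflate
Conditions: Tf2O, aq. Me4NOH, hexanes, 5 °C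
Reagents that add atoms: trifluoromethanesulfonic anhydride, O=S(=O)(OS(=O)(=O)C(F)(F)F)C(F)(F)F
Why: O-triflation of the enolate; the non-chelating tetramethylammonium counter-ion gives the E isomer (OTf trans to the ester).

Step 15
Reactants: 24 4-iodo-2-methoxyphenol
Product: 25 aryl iodide silyl ether
Conditions: TIPSCl, imidazole, DMF, rt
Reagents that add atoms: chlorotri(propan-2-yl)silane, CC(C)[Si](Cl)(C(C)C)C(C)C
Why: Silylation of the phenol with a group that survives the later acidic, oxidative and Mitsunobu steps.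

**Core branch**

Step 16
Reactants: 26 methyl coumalate
Product: 28 cis acid ester, via photopyrone 27 (not isolated)
Conditions: hν (medium-pressure Hg lamp, Pyrex), CH2Cl2, 15 °C; then H2 (1 atm), Pd/C
Reagents that add atoms: none
Why: Photochemical 4π-electrocyclisation to the bicyclic β-lactone, then hydrogenation of the cyclobutene and hydrogenolysis of the allylic C–O bond give the cis-1,3-disubstituted cyclobutane.

Step 17
Reactants: 28 cis acid ester
Product: 30 methyl diacid, via methylated acid ester 29 (not isolated)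
Conditions: LiN(i-Pr)2 (2.2 equiv), THF, −78 → −20 °C; MeI; then LiOH, MeOH/H2O, 60 °C; 1 M HCl
Reagents that add atoms: iodomethane, CI; lithium hydroxide, [Li+].[OH-]
Why: Dianion alkylation methylates the ester enolate carbon (more acidic than the carboxylate α-position) and saponification follows; the cis/trans mixture converges in step 18.

Step 18
Reactants: 30 methyl diacid
Product: 31 bridged anhydride
Conditions: Ac2O, NaOAc (cat.), 140 °C; distil
Reagents that add atoms: none
Why: Cyclodehydration is possible only for the cis diacid, and the trans isomer epimerises at its CH centre through the mixed anhydride and converges on the same bridged anhydride.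

Step 19
Reactants: 31 bridged anhydride
Product: 32 cis amide acid
Conditions: 4-amino-2,3,5,6-tetrafluorobenzotrifluoride, NaH (2.1 equiv), THF, 0 °C → rt; 1 M HCl
Reagents that add atoms: 4-amino-2,3,5,6-tetrafluorobenzotrifluoride, Nc1c(F)c(F)c(C(F)(F)F)c(F)c1F
Why: Anhydride aminolysis at the less hindered carbonyl (on the CH carbon, not the quaternary one) gives the amide and the α-quaternary acid on the same ring face.

Step 20
Reactants: 32 cis amide acid
Product: 33 tert-butyl ester amide
Conditions: tert-butyl 2,2,2-trichloroacetimidate, BF3·OEt2 (cat.), CH2Cl2/cyclohexane, rt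
Reagents that add atoms: tert-butyl 2,2,2-trichloroacetimidate, CC(C)(C)OC(=N)C(Cl)(Cl)Cl
Why: Acid-catalysed O-tert-butylation by the imidate, which needs no attack at the hindered carboxyl carbon.

Step 21
Reactants: 33 tert-butyl ester amide
Product: 34 all-cis vinyl amide
Conditions: Pd(OAc)2 (10 mol %), chiral N-acetyl aminomethyl-oxazoline ligand (20 mol %), vinyl iodide (3 equiv), Ag2CO3 (2 equiv), t-AmylOH, 70 °C, sealed tube
Reagents that add atoms: vinyl iodide, C=CI
Why: Amide-directed enantioselective β-methylene C–H vinylation (divalent/tetravalent palladium cycle): the chiral ligand selects one of the two enantiotopic ring CH2 groups and cyclopalladation places the vinyl group cis to the amide, hence cis to the ester carbonyl.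

Step 22
Reactants: 34 all-cis vinyl amide
Product: 37 trans methyl ester, via N-Boc imide 35 (not isolated), via all-cis diester 36 (not isolated)
Conditions: Boc2O, DMAP (0.2 equiv), MeCN, 40 °C; evaporate; then NaOMe (3 equiv), MeOH, 40 °C; AcOH quench
Reagents that add atoms: sodium methoxide, [Na+].[O-]C
Why: N-Boc activation turns the anilide into an acyl donor for methanolysis, and methoxide then epimerises the ester α-carbon from the strained all-cis form to the thermodynamic form with the ester trans to the vinyl group.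

Step 23
Reactants: 37 trans methyl ester
Product: 38 vinyl acid
Conditions: LiOH·H2O (1.5 equiv), THF/MeOH/H2O, 0 °C → rt; 1 M HCl
Reagents that add atoms: lithium hydroxide, [Li+].[OH-]
Why: Saponification of the only unhindered ester (the α-quaternary tert-butyl ester is inert), with the α-centre already in its thermodynamic configuration.

Step 24
Reactants: 38 vinyl acid
Product: 39 vinyl quinolinyl amide
Conditions: 8-aminoquinoline, EDC·HCl, HOBt, CH2Cl2/DMF, rt
Reagents that add atoms: 8-aminoquinoline, Nc1cccc2cccnc12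
Why: Carbodiimide amide coupling installs the bidentate directing auxiliary before the side-chain ester is introduced, so the ring carboxyl and the side-chain carboxyl never need to be told apart by hydrolysis.

Step 25
Reactants: 39 vinyl quinolinyl amide; 23 methyl (E)-enol triflate
Product: 41 side-chain quinolinyl amide, via alkylborane 40 (not isolated)
Conditions: 9-BBN (2.5 equiv), THF, 0 °C → rt; then 23, PdCl2(dppf) (dppf = 1,1'-bis(diphenylphosphino)ferrocene; 5 mol %), aq. K3PO4, DMF, 50 °C
Reagents that add atoms: none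
Why: Anti-Markovnikov hydroboration of the terminal vinyl group followed by B-alkyl Suzuki–Miyaura coupling at zerovalent palladium, which retains the triflate geometry and so gives the E-trisubstituted methyl enoate.

Step 26
Reactants: 41 side-chain quinolinyl amide; 25 aryl iodide silyl ether
Product: 42 arylated quinolinyl amide
Conditions: 25 (2 equiv), Pd(OAc)2 (10 mol %), Ag2CO3 (1.5 equiv), pivalic acid (1 equiv), t-BuOH, 85 °C
Reagents that add atoms: none
Why: Auxiliary-directed C–H arylation: a five-membered palladacycle forms at the only β-methylene on the amide face, so oxidative addition of the aryl iodide and reductive elimination place the aryl group cis to the amide carbonyl and to the ring methyl.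

Step 27
Reactants: 42 arylated quinolinyl amide
Product: 44 aryl mono acid, via N-Boc amide 43 (not isolated)
Conditions: Boc2O, DMAP, MeCN, 60 °C; then LiOH, H2O2, THF/H2O, 0 °C; Na2SO3; 1 M HCl
Reagents that add atoms: hydrogen peroxide, OO
Why: N-Boc activation and hydroperoxide acyl cleavage at 0 °C remove the auxiliary without epimerising the kinetically set α-centre and without touching the conjugated methyl ester or the tert-butyl ester.

**Union (one carboxyl at a time)**

Step 28
Reactants: 44 aryl mono acid; 21 6-epi-incarvilline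
Product: 45 mono(incarvillyl) ester
Conditions: 21 (1.2 equiv), PPh3 (1.8 equiv), DIAD (1.8 equiv), THF, 0 °C → rt
Reagents that add atoms: none
Why: Mitsunobu esterification of the only free carboxyl, in which the carboxylate displaces the activated C-6 oxygen from the convex face with inversion (6S → 6R).

Step 29
Reactants: 45 mono(incarvillyl) ester
Product: 46 side-chain acid
Conditions: Me3SnOH (6 equiv), 1,2-dichloroethane, 75 °C; then 5% aq. HCl wash, pH 7 buffer
Reagents that add atoms: trimethyltin hydroxide, C[Sn](C)(C)O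
Why: Trimethyltin hydroxide ester cleavage is strongly size-selective, so the methyl enoate is hydrolysed while the doubly flanked secondary cyclopentyl ester, the tert-butyl ester and the aryl silyl ether stay intact and the E-alkene is not isomerised.

Step 30
Reactants: 46 side-chain acid; 21 6-epi-incarvilline
Product: 47 bis(incarvillyl) ester
Conditions: 21 (1.2 equiv), PPh3 (1.8 equiv), DIAD (1.8 equiv), THF, 0 °C → rt
Reagents that add atoms: none
Why: Second Mitsunobu esterification at the newly freed enoic acid, again with inversion at C-6 (6S → 6R) and without activating the acyl carbon, so the enoate cannot deconjugate.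

Step 31
Reactants: 47 bis(incarvillyl) ester
Product: 48 α-quaternary acid
Conditions: TFA/CH2Cl2 1:3, 0 °C → rt; evaporate; pH 7 buffer, extract
Reagents that add atoms: none
Why: Acidolysis (E1) of the tert-butyl ester without base, so no stereocentre can epimerise; the two alkaloid esters and the aryl silyl ether survive and the amines are merely protonated.

Step 32
Reactants: 48 α-quaternary acid; 21 6-epi-incarvilline
Product: 49 silyl-protected triester
Conditions: 21 (1.5 equiv), PPh3 (3 equiv), DIAD (3 equiv), THF/toluene, 0 → 40 °C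
Reagents that add atoms: none
Why: Third Mitsunobu esterification; because the hindered carboxylate acts as the nucleophile and its carbonyl carbon is never attacked, the α-quaternary acid still alkylates with inversion at C-6 (6S → 6R).

Step 33
Reactants: 49 silyl-protected triester
Product: 50 target CNP0251577.3
Conditions: Bu4NF (1.2 equiv), AcOH (1.5 equiv), THF, 0 °C
Reagents that add atoms: none
Why: Fluoride-mediated Si–O cleavage, buffered with acetic acid so the three esters are not touched.

**Compound list**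

1 | (E)-cinnamaldehyde | O=C/C=C/c1ccccc1 | starting material
2 | nitromethane | C[N+](=O)[O-] | starting material
3 | (3E)-1-nitro-4-phenylbut-3-en-2-ol (racemic) | OC(C[N+](=O)[O-])/C=C/c1ccccc1 | intermediate (not isolated)
4 | [(1E,3E)-4-nitrobuta-1,3-dien-1-yl]benzene | [O-][N+](=O)/C=C/C=C/c1ccccc1 | intermediate
5 | propanal | CCC=O | starting material
6 | (2R,3R,4E)-2-methyl-3-(nitromethyl)-5-phenylpent-4-enal | O=C[C@H](C)[C@H](C[N+](=O)[O-])/C=C/c1ccccc1 | intermediate (not isolated)
7 | [(1E,3R,4R)-5,5-dimethoxy-4-methyl-3-(nitromethyl)pent-1-en-1-yl]benzene | COC(OC)[C@H](C)[C@H](C[N+](=O)[O-])/C=C/c1ccccc1 | intermediate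
8 | (2R,3R)-4,4-dimethoxy-3-methyl-2-[(E)-2-phenylethenyl]butan-1-amine | COC(OC)[C@H](C)[C@H](CN)/C=C/c1ccccc1 | intermediate (not isolated)
9 | tert-butyl {(2R,3R)-4,4-dimethoxy-3-methyl-2-[(E)-2-phenylethenyl]butyl}carbamate | COC(OC)[C@H](C)[C@H](CNC(=O)OC(C)(C)C)/C=C/c1ccccc1 | intermediate
10 | tert-butyl {(2R,3R)-4,4-dimethoxy-3-methyl-2-[(E)-2-phenylethenyl]butyl}methylcarbamate | COC(OC)[C@H](C)[C@H](CN(C)C(=O)OC(C)(C)C)/C=C/c1ccccc1 | intermediate
11 | tert-butyl methyl{(2R,3R)-3-methyl-4-oxo-2-[(E)-2-phenylethenyl]butyl}carbamate | O=C[C@H](C)[C@H](CN(C)C(=O)OC(C)(C)C)/C=C/c1ccccc1 | intermediate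
12 | tert-butyl {(2R)-4-hydroxy-3-methyl-2-[(E)-2-phenylethenyl]hex-5-en-1-yl}methylcarbamate (epimers at C-3 and C-4) | C=CC(O)C(C)[C@H](CN(C)C(=O)OC(C)(C)C)/C=C/c1ccccc1 | intermediate
13 | tert-butyl {[(1R)-4-hydroxy-5-methylcyclopent-2-en-1-yl]methyl}methylcarbamate (epimers at C-4 and C-5) | OC1C=C[C@@H](CN(C)C(=O)OC(C)(C)C)C1C | intermediate
14 | tert-butyl methyl{[(1R)-5-methyl-4-oxocyclopent-2-en-1-yl]methyl}carbamate (C-5 epimers) | O=C1C=C[C@@H](CN(C)C(=O)OC(C)(C)C)C1C | intermediate
15 | N-methyl-1-[(1R)-5-methyl-4-oxocyclopent-2-en-1-yl]methanaminium trifluoroacetate (C-5 epimers) | O=C1C=C[C@@H](C[NH2+]C)C1C.[O-]C(=O)C(F)(F)F | intermediate (not isolated)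
16 | diethyl [2-(methyl{[(1R)-5-methyl-4-oxocyclopent-2-en-1-yl]methyl}amino)-2-oxoethyl]phosphonate (C-5 epimers) | O=C1C=C[C@@H](CN(C)C(=O)CP(=O)(OCC)OCC)C1C | intermediate
17 | diethyl [(4aR,7aS)-2,7-dimethyl-3,6-dioxooctahydro-1H-cyclopenta[c]pyridin-4-yl]phosphonate (cis-fused; epimers at C-4 and C-7) | O=C1C[C@@H]2[C@@H](CN(C)C(=O)C2P(=O)(OCC)OCC)C1C | intermediate
18 | (4aR,7aR)-2,7-dimethyl-4-methylidenehexahydro-1H-cyclopenta[c]pyridine-3,6(2H,4H)-dione (cis-fused; C-7 epimers) | O=C1C[C@@H]2[C@@H](CN(C)C(=O)C2=C)C1C | intermediate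
19 | (4R,4aR,7R,7aR)-2,4,7-trimethylhexahydro-1H-cyclopenta[c]pyridine-3,6(2H,4H)-dione (7-epimer of 20) | O=C1C[C@@H]2[C@@H](CN(C)C(=O)[C@@H]2C)[C@H]1C | intermediate (not isolated)
20 | (4R,4aR,7S,7aR)-2,4,7-trimethylhexahydro-1H-cyclopenta[c]pyridine-3,6(2H,4H)-dione (H-4, H-4a, H-7a on one face; 7-methyl trans to C-1) | O=C1C[C@@H]2[C@@H](CN(C)C(=O)[C@@H]2C)[C@@H]1C | intermediate
21 | (4R,4aS,6S,7S,7aR)-2,4,7-trimethyloctahydro-1H-cyclopenta[c]pyridin-6-ol (6-epi-incarvilline) | O[C@H]1C[C@@H]2[C@@H](CN(C)C[C@@H]2C)[C@@H]1C | intermediate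
22 | methyl 3-oxobutanoate (methyl acetoacetate) | CC(=O)CC(=O)OC | starting material
23 | methyl (2E)-3-{[(trifluoromethyl)sulfonyl]oxy}but-2-enoate | C/C(OS(=O)(=O)C(F)(F)F)=C\C(=O)OC | intermediate
24 | 4-iodo-2-methoxyphenol | COc1cc(I)ccc1O | starting material
25 | (4-iodo-2-methoxyphenoxy)tri(propan-2-yl)silane | COc1cc(I)ccc1O[Si](C(C)C)(C(C)C)C(C)C | intermediate
26 | methyl 2-oxo-2H-pyran-5-carboxylate (methyl coumalate) | COC(=O)C1=COC(=O)C=C1 | starting material
27 | methyl 3-oxo-2-oxabicyclo[2.2.0]hex-5-ene-6-carboxylate (racemic, cis-fused) | COC(=O)C1=CC2C(=O)OC12 | intermediate (not isolated)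
28 | cis-3-(methoxycarbonyl)cyclobutane-1-carboxylic acid | C1[C@H](C(=O)OC)C[C@@H]1C(=O)O | intermediate
29 | 3-(methoxycarbonyl)-3-methylcyclobutane-1-carboxylic acid (cis/trans mixture) | COC(=O)C1(C)CC(C1)C(=O)O | intermediate (not isolated)
30 | 1-methylcyclobutane-1,3-dicarboxylic acid (cis/trans mixture) | CC1(CC(C1)C(=O)O)C(=O)O | intermediate
31 | 1-methyl-3-oxabicyclo[3.1.1]heptane-2,4-dione | CC12CC(C1)C(=O)OC2=O | intermediate
32 | cis-1-methyl-3-{[2,3,5,6-tetrafluoro-4-(trifluoromethyl)phenyl]carbamoyl}cyclobutane-1-carboxylic acid (carboxyl and carbamoyl on the same face) | C1[C@H](C(=O)Nc2c(F)c(F)c(C(F)(F)F)c(F)c2F)C[C@]1(C)C(=O)O | intermediate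
33 | tert-butyl cis-1-methyl-3-{[2,3,5,6-tetrafluoro-4-(trifluoromethyl)phenyl]carbamoyl}cyclobutane-1-carboxylate | C1[C@H](C(=O)Nc2c(F)c(F)c(C(F)(F)F)c(F)c2F)C[C@]1(C)C(=O)OC(C)(C)C | intermediate
34 | tert-butyl (1R,2S,3S)-2-ethenyl-1-methyl-3-{[2,3,5,6-tetrafluoro-4-(trifluoromethyl)phenyl]carbamoyl}cyclobutane-1-carboxylate (ester carbonyl, vinyl and carbamoyl on one face) | C1[C@H](C(=O)Nc2c(F)c(F)c(C(F)(F)F)c(F)c2F)[C@H](C=C)[C@]1(C)C(=O)OC(C)(C)C | intermediate
35 | N-tert-butoxycarbonyl derivative of 34 | C1[C@H](C(=O)N(C(=O)OC(C)(C)C)c2c(F)c(F)c(C(F)(F)F)c(F)c2F)[C@H](C=C)[C@]1(C)C(=O)OC(C)(C)C | intermediate (not isolated)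
36 | 1-tert-butyl 3-methyl (1R,2S,3S)-2-ethenyl-1-methylcyclobutane-1,3-dicarboxylate (all-cis) | C1[C@H](C(=O)OC)[C@H](C=C)[C@]1(C)C(=O)OC(C)(C)C | intermediate (not isolated)
37 | 1-tert-butyl 3-methyl (1R,2S,3R)-2-ethenyl-1-methylcyclobutane-1,3-dicarboxylate (methyl ester trans to vinyl) | C1[C@@H](C(=O)OC)[C@H](C=C)[C@]1(C)C(=O)OC(C)(C)C | intermediate
38 | (1R,2S,3R)-3-(tert-butoxycarbonyl)-2-ethenyl-3-methylcyclobutane-1-carboxylic acid (carboxyl trans to vinyl) | C1[C@@H](C(=O)O)[C@H](C=C)[C@]1(C)C(=O)OC(C)(C)C | intermediate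
39 | tert-butyl (1R,2S,3R)-2-ethenyl-1-methyl-3-(quinolin-8-ylcarbamoyl)cyclobutane-1-carboxylate | C1[C@@H](C(=O)Nc2cccc3cccnc23)[C@H](C=C)[C@]1(C)C(=O)OC(C)(C)C | intermediate
40 | tert-butyl (1R,2S,3R)-2-[2-(9-borabicyclo[3.3.1]nonan-9-yl)ethyl]-1-methyl-3-(quinolin-8-ylcarbamoyl)cyclobutane-1-carboxylate | C1[C@@H](C(=O)Nc2cccc3cccnc23)[C@H](CCB2C3CCCC2CCC3)[C@]1(C)C(=O)OC(C)(C)C | intermediate (not isolated)
41 | tert-butyl (1R,2S,3R)-2-[(3E)-5-methoxy-3-methyl-5-oxopent-3-en-1-yl]-1-methyl-3-(quinolin-8-ylcarbamoyl)cyclobutane-1-carboxylate | C1[C@@H](C(=O)Nc2cccc3cccnc23)[C@H](CC/C(C)=C/C(=O)OC)[C@]1(C)C(=O)OC(C)(C)C | intermediate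
42 | tert-butyl (1S,2R,3S,4S)-4-[(3E)-5-methoxy-3-methyl-5-oxopent-3-en-1-yl]-2-{3-methoxy-4-[(triisopropylsilyl)oxy]phenyl}-1-methyl-3-(quinolin-8-ylcarbamoyl)cyclobutane-1-carboxylate | COc1cc([C@H]2[C@@H](C(=O)Nc3cccc4cccnc34)[C@H](CC/C(C)=C/C(=O)OC)[C@]2(C)C(=O)OC(C)(C)C)ccc1O[Si](C(C)C)(C(C)C)C(C)C | intermediate
43 | N-tert-butoxycarbonyl derivative of 42 | COc1cc([C@H]2[C@@H](C(=O)N(C(=O)OC(C)(C)C)c3cccc4cccnc34)[C@H](CC/C(C)=C/C(=O)OC)[C@]2(C)C(=O)OC(C)(C)C)ccc1O[Si](C(C)C)(C(C)C)C(C)C | intermediate (not isolated)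
44 | (1S,2R,3S,4S)-3-(tert-butoxycarbonyl)-4-[(3E)-5-methoxy-3-methyl-5-oxopent-3-en-1-yl]-2-{3-methoxy-4-[(triisopropylsilyl)oxy]phenyl}-3-methylcyclobutane-1-carboxylic acid | COc1cc([C@H]2[C@@H](C(=O)O)[C@H](CC/C(C)=C/C(=O)OC)[C@]2(C)C(=O)OC(C)(C)C)ccc1O[Si](C(C)C)(C(C)C)C(C)C | intermediate
45 | 1-tert-butyl 3-[(4R,4aS,6R,7S,7aR)-2,4,7-trimethyloctahydro-1H-cyclopenta[c]pyridin-6-yl] (1S,2R,3S,4S)-4-[(3E)-5-methoxy-3-methyl-5-oxopent-3-en-1-yl]-2-{3-methoxy-4-[(triisopropylsilyl)oxy]phenyl}-1-methylcyclobutane-1,3-dicarboxylate | COc1cc([C@H]2[C@@H](C(=O)O[C@@H]3C[C@@H]4[C@@H](CN(C)C[C@@H]4C)[C@@H]3C)[C@H](CC/C(C)=C/C(=O)OC)[C@]2(C)C(=O)OC(C)(C)C)ccc1O[Si](C(C)C)(C(C)C)C(C)C | intermediate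
46 | side-chain acid: 45 with its methyl ester hydrolysed to the free (2E)-3-methylpent-2-enoic acid terminus (ring tert-butyl ester and C-3 incarvillyl ester retained) | COc1cc([C@H]2[C@@H](C(=O)O[C@@H]3C[C@@H]4[C@@H](CN(C)C[C@@H]4C)[C@@H]3C)[C@H](CC/C(C)=C/C(=O)O)[C@]2(C)C(=O)OC(C)(C)C)ccc1O[Si](C(C)C)(C(C)C)C(C)C | intermediate
47 | bis(incarvillyl) ester: 46 esterified at the side-chain carboxyl with a second (4R,4aS,6R,7S,7aR)-2,4,7-trimethyloctahydro-1H-cyclopenta[c]pyridin-6-yl group (ring tert-butyl ester retained) | COc1cc([C@H]2[C@@H](C(=O)O[C@@H]3C[C@@H]4[C@@H](CN(C)C[C@@H]4C)[C@@H]3C)[C@H](CC/C(C)=C/C(=O)O[C@@H]3C[C@@H]4[C@@H](CN(C)C[C@@H]4C)[C@@H]3C)[C@]2(C)C(=O)OC(C)(C)C)ccc1O[Si](C(C)C)(C(C)C)C(C)C | intermediate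
48 | α-quaternary acid: 47 with the tert-butyl ester cleaved to the free ring C-1 carboxylic acid (both incarvillyl esters retained) | COc1cc([C@H]2[C@@H](C(=O)O[C@@H]3C[C@@H]4[C@@H](CN(C)C[C@@H]4C)[C@@H]3C)[C@H](CC/C(C)=C/C(=O)O[C@@H]3C[C@@H]4[C@@H](CN(C)C[C@@H]4C)[C@@H]3C)[C@]2(C)C(=O)O)ccc1O[Si](C(C)C)(C(C)C)C(C)C | intermediate
49 | O-triisopropylsilyl ether of the target (all three carboxyls as (4R,4aS,6R,7S,7aR)-2,4,7-trimethyloctahydro-1H-cyclopenta[c]pyridin-6-yl esters) | COc1cc([C@H]2[C@@H](C(=O)O[C@@H]3C[C@@H]4[C@@H](CN(C)C[C@@H]4C)[C@@H]3C)[C@H](CC/C(C)=C/C(=O)O[C@@H]3C[C@@H]4[C@@H](CN(C)C[C@@H]4C)[C@@H]3C)[C@]2(C)C(=O)O[C@@H]2C[C@@H]3[C@@H](CN(C)C[C@@H]3C)[C@@H]2C)ccc1O[Si](C(C)C)(C(C)C)C(C)C | intermediate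
50 | CNP0251577.3: tris[(4R,4aS,6R,7S,7aR)-2,4,7-trimethyloctahydro-1H-cyclopenta[c]pyridin-6-yl] triester of (1S,2R,3S,4S)-4-[(3E)-4-carboxy-3-methylbut-3-en-1-yl]-2-(4-hydroxy-3-methoxyphenyl)-1-methylcyclobutane-1,3-dicarboxylic acid | COc1cc([C@H]2[C@@H](C(=O)O[C@@H]3C[C@@H]4[C@@H](CN(C)C[C@@H]4C)[C@@H]3C)[C@H](CC/C(C)=C/C(=O)O[C@@H]3C[C@@H]4[C@@H](CN(C)C[C@@H]4C)[C@@H]3C)[C@]2(C)C(=O)O[C@@H]2C[C@@H]3[C@@H](CN(C)C[C@@H]3C)[C@@H]2C)ccc1O | target

**Step count and risks**

Total step count: 33.
Longest linear sequence: 19 steps (alcohol branch, steps 1–13, then steps 28–33; the core branch, steps 16–27 then 28–33, is 18 steps), which is 19/33 of the total.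

Three steps most likely to fail:

Step 21 (enantioselective C–H vinylation of 33). The ligand may give low ee or poor conversion on this 3,3-disubstituted ring. The fallback replaces asymmetric catalysis by an auxiliary-directed racemic coupling and a resolution. It sets out from anhydride 31: opening with 8-aminoquinoline (NaH, THF) gives cis-1-methyl-3-(quinolin-8-ylcarbamoyl)cyclobutane-1-carboxylic acid F1; tert-butyl trichloroacetimidate gives its tert-butyl ester F2; ligand-free Pd(OAc)2/AgOAc with vinyl iodide (toluene, 80 °C) gives the racemic all-cis vinyl quinolinyl amide F3. The enantiomers of F3 are separated by preparative chiral SFC, the (1R,2S,3S) enantiomer is converted with Boc2O/DMAP into the N-Boc quinolinyl amide F4, and NaOMe/MeOH then gives 36 and, after epimerisation, 37, where the route is rejoined.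

Step 26 (C–H arylation of 41 beside the quaternary carbon). The palladacycle must form and couple next to a fully substituted carbon bearing a cis methyl group. The fallback drops the auxiliary before the arylation and lets the carboxylate itself direct. It sets out from 41: Boc2O/DMAP gives the N-tert-butoxycarbonyl derivative of 41 F5, and LiOH/H2O2 at 0 °C gives (1R,2S,3R)-3-(tert-butoxycarbonyl)-2-[(3E)-5-methoxy-3-methyl-5-oxopent-3-en-1-yl]-3-methylcyclobutane-1-carboxylic acid F6. F6 is arylated with 25 under carboxylate-directed conditions (Pd(OAc)2, N-acetylglycine as ligand, Ag2CO3, K2HPO4, hexafluoroisopropanol, 90 °C). The free carboxylate binds palladium in a smaller, less crowded chelate and again delivers the aryl group cis to the carboxyl, so the route is rejoined directly at 44.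

Step 32 (third Mitsunobu, at the α-quaternary acid). The hindered carboxylate may be too poor a nucleophile for the secondary alkoxyphosphonium. The fallback inverts the alcohol first and then acylates with retention. It sets out from 21 and 48: 21 with 4-nitrobenzoic acid, PPh3 and DIAD gives (4R,4aS,6R,7S,7aR)-2,4,7-trimethyloctahydro-1H-cyclopenta[c]pyridin-6-yl 4-nitrobenzoate F7, and K2CO3 in MeOH gives incarvilline F8. Acid 48 with 1-chloro-N,N,2-trimethylprop-1-en-1-amine (CH2Cl2, 0 °C) gives the acid chloride of 48 F9, which with F8 (1.5 equiv), pyridine and DMAP in CH2Cl2 at 0 → 40 °C gives 49, where the route is rejoined.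

**Further compounds**

F1 | step 21 | cis-1-methyl-3-(quinolin-8-ylcarbamoyl)cyclobutane-1-carboxylic acid | C1[C@H](C(=O)Nc2cccc3cccnc23)C[C@]1(C)C(=O)O
F2 | step 21 | tert-butyl cis-1-methyl-3-(quinolin-8-ylcarbamoyl)cyclobutane-1-carboxylate | C1[C@H](C(=O)Nc2cccc3cccnc23)C[C@]1(C)C(=O)OC(C)(C)C
F3 | step 21 | racemic tert-butyl (1R*,2S*,3S*)-2-ethenyl-1-methyl-3-(quinolin-8-ylcarbamoyl)cyclobutane-1-carboxylate (drawn: the enantiomer carried on) | C1[C@H](C(=O)Nc2cccc3cccnc23)[C@H](C=C)[C@]1(C)C(=O)OC(C)(C)C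
F4 | step 21 | tert-butyl (1R,2S,3S)-3-[(tert-butoxycarbonyl)(quinolin-8-yl)carbamoyl]-2-ethenyl-1-methylcyclobutane-1-carboxylate | C1[C@H](C(=O)N(C(=O)OC(C)(C)C)c2cccc3cccnc23)[C@H](C=C)[C@]1(C)C(=O)OC(C)(C)C
F5 | step 26 | N-tert-butoxycarbonyl derivative of 41 | C1[C@@H](C(=O)N(C(=O)OC(C)(C)C)c2cccc3cccnc23)[C@H](CC/C(C)=C/C(=O)OC)[C@]1(C)C(=O)OC(C)(C)C
F6 | step 26 | (1R,2S,3R)-3-(tert-butoxycarbonyl)-2-[(3E)-5-methoxy-3-methyl-5-oxopent-3-en-1-yl]-3-methylcyclobutane-1-carboxylic acid | C1[C@@H](C(=O)O)[C@H](CC/C(C)=C/C(=O)OC)[C@]1(C)C(=O)OC(C)(C)C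
F7 | step 32 | (4R,4aS,6R,7S,7aR)-2,4,7-trimethyloctahydro-1H-cyclopenta[c]pyridin-6-yl 4-nitrobenzoate | O=C(O[C@@H]1C[C@@H]2[C@@H](CN(C)C[C@@H]2C)[C@@H]1C)c1ccc(cc1)[N+](=O)[O-]
F8 | step 32 | (4R,4aS,6R,7S,7aR)-2,4,7-trimethyloctahydro-1H-cyclopenta[c]pyridin-6-ol (incarvilline) | O[C@@H]1C[C@@H]2[C@@H](CN(C)C[C@@H]2C)[C@@H]1C
F9 | step 32 | acid chloride of 48 (ring C-1 carbonyl chloride; both incarvillyl esters and the silyl ether retained) | COc1cc([C@H]2[C@@H](C(=O)O[C@@H]3C[C@@H]4[C@@H](CN(C)C[C@@H]4C)[C@@H]3C)[C@H](CC/C(C)=C/C(=O)O[C@@H]3C[C@@H]4[C@@H](CN(C)C[C@@H]4C)[C@@H]3C)[C@]2(C)C(Cl)=O)ccc1O[Si](C(C)C)(C(C)C)C(C)C
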